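Readings and results are simulated for an exercise, noise included.

Dusk's last reading is 19.5% of the substrate charged after 20.0 h, although its 0.030 M of reagent, there the limiting reagent, would allow 60.0%, and two chemists part over that gap before the new flasks are read.

all flasks: substrate 0.050 M
- dusk: reagent 0.030 M; temperature 100 °C; run made earlier
- teal: reagent 0.0600 M; temperature 100 °C; time 2.5 d
- ochre: reagent 0.0600 M; temperature 40 °C; time 2.5 d
- blue: reagent 0.0600 M; temperature 70 °C; time 2.5 d

dusk run (percent of the substrate charged): time / h: target / % = 1.33: 3.9; 3.00: 8.5; 8.00: 15.4; 20.0: 19.5

(readings scatter by 1 percentage point)

1. the best flask by amount of target, in percent of the substrate charged; "all alike" if 1.5 percentage points covers them all (teal / ochre / blue / all alike)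
2. amount of target at the end, in percent of the substrate charged, teal
3. amount of target at the end, in percent of the substrate charged, ochre
4. amount of target at the end, in percent of the substrate charged, blue

- what was read earlier has a scatter of 1 percentage point, one standard deviation
- steps that have been proposed: substrate + reagent <-> intermediate; intermediate <-> target + by-product; substrate -> decomposition product; target <-> isomer of the product
- the earlier runs do not show what temperature does; that part of a forecast is a guess

The first chemist holds that decomposition of the substrate races the formation of target, so that dusk levelled off with its substrate used up and more reagent simply wins a larger share of it. The second writes the balance of the reagent: if each target spends one reagent and one substrate, dusk at its last reading still has 0.0202 M of reagent and 0.0403 M of substrate, which gives 0.117 for her stop quotient, target times by-product over substrate left times reagent left, a reading that carries the scatter of that point. Holding this quotient on teal's charge at the same 100 °C, she expects 0.0139 M of target, which is 27.8%, with 72.2% of the substrate still present, whereas the first view has teal's substrate gone.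

The forecast states “So the plateau is not set by reagent supply.” It splits the loss into about 0.036 per hour to target and 0.15 to decomposition, notes about 29% under equilibrium, where the second chemist reckons 27.8%, and commits to the competition number: teal 33%, ochre 3%, blue 25%, best flask teal. Its temperature figures are a guess, since the earlier runs do not show what temperature does.

Teal is best at 31.5%, against ochre 0.121% and blue 15.0%.

    substrate + reagent ⇌ intermediate (K = 1.50 /M, k = 0.00142 /M/s, Ea = 97.0 kJ/mol, ΔH = −16.0 kJ/mol)
    intermediate ⇌ target + by-product (K = 0.160 M, k = 2.59 × 10⁻⁴ /s, Ea = 111 kJ/mol, ΔH = −38.0 kJ/mol)
    substrate → decomposition product (k = 1.52 × 10⁻⁷ /s, Ea = 128 kJ/mol)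
    target ⇌ isomer of the product (K = 0.139, k = 3.22 × 10⁻⁴ /s, Ea = 127 kJ/mol, ΔH = −14.0 kJ/mol)
    (constants at 100 °C)

The forecast's figure for teal lies nearer the result than the second chemist's, yet teal ends with 58.5% of its substrate, against her 72.2% and the first view's none, and with 2.05% as decomposition product. With teal's by-product as it stands, teal's quotient is 0.241 at 2.50 d and 0.241 at 25.0 d, the two alike, while decomposition, the first view's ground, climbs in teal to 17.5% by that later time. Blue, at 70 °C, ends its 2.5 d with a quotient of 0.0374, lower than teal's, and blue's target reaches 46.2% by 25.0 d.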